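**Assumption:** the SMILES is read literally: both ring alkenes are ring-cis (C2/C9 and C3/C6 on the same side; CIP E because of the CH2O groups) and the centres are 6R,7R,8R (H6/H7 trans, H7/H8 cis). Germacrane numbering (ring C1–C10, lactone carbons C11–C13, C14 on C10, C15 on C4) is used for every intermediate.

## Retrosynthetic overview

1. Target 21 ⇐ lactonisation of anti-6,8-diol ester 20 ⇐ hydroxyl-directed reduction of β-hydroxy enone 19 (sets C6).
2. Ten-membered ring ⇐ ring expansion of bicyclo[4.4.0] tertiary homoallylic alcohol 16 by cleavage of its C1–C6 ring-fusion bond (6→10); this gives the C6 ketone, the ring-cis C1=C10 alkene and the C14 methacrylate in one operation.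
3. 16 ⇐ intramolecular indium Barbier allylation of enone 14 (C6–C7 bond, ring B, C7 stereocentre).
4. 14 ⇐ asymmetric Hosomi–Sakurai union of allylsilane 7 with enal 12 (C8–C9 bond, C8 stereocentre).
5. 7 ⇐ cyclohexane-1,3-dione (ring A, whose endocyclic alkene becomes the ring-cis C4=C5); 12 ⇐ dimethoxyacetaldehyde + isopropyl acrylate. Ring order: ring A, ring B, ten-membered ring by expansion, lactone last.

## Route

Step 1
Reactants: 1 cyclohexane-1,3-dione
Product: 2 3-bromocyclohex-2-en-1-one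
Conditions: (COBr)2, DMF (cat.), CH2Cl2, 0 °C → rt
Reagents that add atoms: oxalyl bromide, BrC(=O)C(=O)Br
Why: Vilsmeier-type activation of the vinylogous acid replaces the enol OH by bromide (vinylogous acyl bromide formation).

Step 2
Reactants: 2 3-bromocyclohex-2-en-1-one
Product: 3 3-(hydroxymethyl)cyclohex-2-en-1-one
Conditions: Bu3SnCH2OH, Pd(PPh3)4 (5 mol %), 1,4-dioxane, 90 °C
Reagents that add atoms: (tributylstannyl)methanol, OC[Sn](CCCC)(CCCC)CCCC
Why: Stille cross-coupling (hydroxymethyl transfer) at the activated β-bromoenone carbon installs C15 with its oxygen.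

Step 3
Reactants: 3 3-(hydroxymethyl)cyclohex-2-en-1-one
Product: 4 3-({[tert-butyl(dimethyl)silyl]oxy}methyl)cyclohex-2-en-1-one
Conditions: TBSCl, imidazole, DMF, rt
Reagents that add atoms: tert-butyl(chloro)dimethylsilane, CC(C)(C)[Si](C)(C)Cl
Why: Standard silylation of the primary alcohol so that C15–O survives the enolate, Lewis acid and palladium steps.

Step 4
Reactants: 4 silyl ether enone; 5 (2-bromoprop-2-en-1-yl)trimethylsilane
Product: 7 3-({[tert-butyl(dimethyl)silyl]oxy}methyl)-6-[3-(trimethylsilyl)prop-1-en-2-yl]cyclohex-2-en-1-one (racemic), via lithium dienolate 6 (not isolated)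
Conditions: LiN(SiMe3)2, THF, −78 °C; then 5, Pd2(dba)3 (2.5 mol %), P(t-Bu)3 (6 mol %), −78 °C → rt
Reagents that add atoms: none
Why: Kinetic α′-deprotonation gives the cross-conjugated enolate, which undergoes palladium-catalysed ketone α-alkenylation (enolate cross-coupling) with the vinyl bromide to form C1–C10; the new centre C1 is racemic and is later destroyed.

Step 5
Reactants: 8 2,2-dimethoxyacetaldehyde; 9 propan-2-yl prop-2-enoate
Product: 10 propan-2-yl 3-hydroxy-4,4-dimethoxy-2-methylidenebutanoate (racemic)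
Conditions: DABCO (0.5 equiv), 1,4-dioxane/H2O, rt
Reagents that add atoms: none
Why: Morita–Baylis–Hillman reaction of an activated α-alkoxy aldehyde forms the C7–C11 bond; the isopropyl ester is chosen to slow premature lactonisation later.

Step 6
Reactants: 10 Baylis–Hillman adduct
Product: 12 propan-2-yl (2Z)-2-(bromomethyl)-4-oxobut-2-enoate, via bromo acetal 11 (not isolated)
Conditions: PBr3, Et2O, 0 °C; then 2 M HCl, acetone/H2O, rt
Reagents that add atoms: phosphorus tribromide, BrP(Br)Br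
Why: SN2′ bromination of the Baylis–Hillman alcohol gives the thermodynamically preferred Z allylic bromide (C8 cis to CH2Br), and acid hydrolysis of the acetal unmasks the C8 aldehyde.

Step 7
Reactants: 7 allylsilane enone; 12 bromo enal
Product: 14 propan-2-yl (2Z,4R)-2-(bromomethyl)-4-hydroxy-6-[4-({[tert-butyl(dimethyl)silyl]oxy}methyl)-2-oxocyclohex-3-en-1-yl]hepta-2,6-dienoate (8R; both C1 epimers), via trimethylsilyl ether 13 (not isolated)
Conditions: acyloxyborane from (2R,3R)-2-O-(2,6-diisopropoxybenzoyl)tartaric acid and BH3·THF (20 mol %), EtCN, −78 °C; then 1 M HCl, THF, 0 °C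
Reagents that add atoms: none
Why: Catalytic asymmetric Hosomi–Sakurai allylation, in which the chiral Lewis acid directs the 2-substituted allylsilane to the Re face of the aldehyde (1,2-addition), forms C8–C9 and sets C8 as R.

Step 8
Reactants: 14 hydroxy allylic bromide
Product: 15 propan-2-yl 2-[(1R,2R,8aS)-2,8a-dihydroxy-4-methylidene-7-({[tert-butyl(dimethyl)silyl]oxy}methyl)-1,2,3,4,4a,5,6,8a-octahydronaphthalen-1-yl]prop-2-enoate (7R,8R; both C1 epimers)
Conditions: indium powder (1.5 equiv), THF/H2O 3:1, 0.01 M, rt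
Reagents that add atoms: none
Why: Intramolecular indium Barbier allylation (SE2′, closed transition state) forms C6–C7 and ring B; the free C8 hydroxyl binds indium and is held in the allyl plane, so C7 attacks the ketone from the C9 face, giving H7/H8 cis (7R) with the tertiary OH cis to the C7 side chain.

Step 9
Reactants: 15 bicyclic diol ester
Product: 16 propan-2-yl 2-[(1R,2R,8aS)-2-{[tert-butyl(dimethyl)silyl]oxy}-8a-hydroxy-4-methylidene-7-({[tert-butyl(dimethyl)silyl]oxy}methyl)-1,2,3,4,4a,5,6,8a-octahydronaphthalen-1-yl]prop-2-enoate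
Conditions: TBSOTf (1.05 equiv), 2,6-lutidine, CH2Cl2, −78 °C
Reagents that add atoms: tert-butyldimethylsilyl trifluoromethanesulfonate, CC(C)(C)[Si](C)(C)OS(=O)(=O)C(F)(F)F
Why: The secondary C8 hydroxyl is silylated selectively over the hindered tertiary C6 hydroxyl, which must stay free as the trigger for ring expansion.

Step 10
Reactants: 16 bicyclic tertiary homoallylic alcohol
Product: 17 {(1E,5E,8R,9R)-9-{[tert-butyl(dimethyl)silyl]oxy}-5-({[tert-butyl(dimethyl)silyl]oxy}methyl)-7-oxo-8-[3-oxo-3-(propan-2-yloxy)prop-1-en-2-yl]cyclodeca-1,5-dien-1-yl}methyl 2-methylprop-2-enoate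
Conditions: Pd(O2CCF3)2 (10 mol %), 4,5-diazafluoren-9-one (12 mol %), methacrylic acid (5 equiv), Cs2CO3 (20 mol %), 1,4-benzoquinone (2 equiv), 4 Å MS, 1,4-dioxane, 60 °C
Reagents that add atoms: methacrylic acid, C=C(C)C(=O)O
Why: Proposed new method: the tertiary alkoxide bound to divalent palladium undergoes β-allyl (β-carbon) elimination across the electron-rich C10=C14 alkene, cleaving the C1–C6 ring-fusion bond to give the C6 ketone and a ten-membered allyl–palladium carboxylate; this equilibrates to the less strained ring-cis allyl (so both C1 epimers converge) and benzoquinone-promoted C–O reductive elimination at the unhindered C14 terminus delivers the methacrylate and zerovalent palladium, which benzoquinone reoxidises. The closest known reactions are palladium-catalysed retro-allylation of tertiary homoallylic alcohols, oxidative ring-opening of tert-cyclobutanols, and palladium/benzoquinone allylic acyloxylation through allyl–palladium carboxylates.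

Step 11
Reactants: 17 ring-expanded bis-silyl ether
Product: 19 {(1E,5E,8R,9R)-5-(acetoxymethyl)-9-hydroxy-7-oxo-8-[3-oxo-3-(propan-2-yloxy)prop-1-en-2-yl]cyclodeca-1,5-dien-1-yl}methyl 2-methylprop-2-enoate, via diol 18 (not isolated)
Conditions: HF·pyridine, THF, 0 °C → rt; then AcCl (1.1 equiv), 2,4,6-collidine, CH2Cl2, −78 °C
Reagents that add atoms: acetyl chloride, CC(Cl)=O
Why: Fluoride removes both silyl ethers, and low-temperature acetyl chloride/collidine acetylates the primary allylic C15 hydroxyl selectively over the hindered secondary C8 hydroxyl.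

Step 12
Reactants: 19 β-hydroxy enone
Product: 21 [(3aR,4R,6E,10E,11aR)-10-(acetoxymethyl)-4-hydroxy-3-methylidene-2-oxo-2,3,3a,4,5,8,9,11a-octahydrocyclodeca[b]furan-6-yl]methyl 2-methylprop-2-enoate, via anti-diol ester 20 (not isolated)
Conditions: Me4NBH(OAc)3, MeCN/AcOH 1:1, −30 °C; then CSA (10 mol %), CH2Cl2, rt
Reagents that add atoms: none
Why: Evans–Saksena reduction delivers hydride intramolecularly from the C8-bound acetoxyborohydride, giving the 1,3-anti diol (6R) without touching esters or enoates; acid then closes the 6-hydroxyl (anti to C11) onto the isopropyl ester to give the trans-fused 6,12-lactone, the arrangement found in 8β-hydroxy germacranolides.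

## Compound list

1 | cyclohexane-1,3-dione | O=C1CCCC(=O)C1 | starting material
2 | 3-bromocyclohex-2-en-1-one | O=C1C=C(Br)CCC1 | intermediate
3 | 3-(hydroxymethyl)cyclohex-2-en-1-one | O=C1C=C(CO)CCC1 | intermediate
4 | 3-({[tert-butyl(dimethyl)silyl]oxy}methyl)cyclohex-2-en-1-one | O=C1C=C(CO[Si](C)(C)C(C)(C)C)CCC1 | intermediate
5 | (2-bromoprop-2-en-1-yl)trimethylsilane | C=C(Br)C[Si](C)(C)C | starting material
6 | lithium 5-({[tert-butyl(dimethyl)silyl]oxy}methyl)cyclohexa-1,5-dien-1-olate | [Li+].[O-]C1=CCCC(CO[Si](C)(C)C(C)(C)C)=C1 | intermediate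
7 | 3-({[tert-butyl(dimethyl)silyl]oxy}methyl)-6-[3-(trimethylsilyl)prop-1-en-2-yl]cyclohex-2-en-1-one (racemic at C1) | O=C1C=C(CO[Si](C)(C)C(C)(C)C)CCC1C(=C)C[Si](C)(C)C | intermediate
8 | 2,2-dimethoxyacetaldehyde | COC(OC)C=O | starting material
9 | propan-2-yl prop-2-enoate | C=CC(=O)OC(C)C | starting material
10 | propan-2-yl 3-hydroxy-4,4-dimethoxy-2-methylidenebutanoate (racemic) | CC(C)OC(=O)C(=C)C(O)C(OC)OC | intermediate
11 | propan-2-yl (2Z)-2-(bromomethyl)-4,4-dimethoxybut-2-enoate | BrC/C(C(=O)OC(C)C)=C\C(OC)OC | intermediate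
12 | propan-2-yl (2Z)-2-(bromomethyl)-4-oxobut-2-enoate | BrC/C(C(=O)OC(C)C)=C\C=O | intermediate
13 | trimethylsilyl ether of 14 (8R; C1 epimers) | O=C1C=C(CO[Si](C)(C)C(C)(C)C)CCC1C(=C)C[C@@H](O[Si](C)(C)C)/C=C(\CBr)C(=O)OC(C)C | intermediate
14 | propan-2-yl (2Z,4R)-2-(bromomethyl)-4-hydroxy-6-[4-({[tert-butyl(dimethyl)silyl]oxy}methyl)-2-oxocyclohex-3-en-1-yl]hepta-2,6-dienoate (8R; C1 epimers) | O=C1C=C(CO[Si](C)(C)C(C)(C)C)CCC1C(=C)C[C@@H](O)/C=C(\CBr)C(=O)OC(C)C | intermediate
15 | propan-2-yl 2-[(1R,2R,8aS)-2,8a-dihydroxy-4-methylidene-7-({[tert-butyl(dimethyl)silyl]oxy}methyl)-1,2,3,4,4a,5,6,8a-octahydronaphthalen-1-yl]prop-2-enoate (7R,8R; tertiary OH cis to the C7 side chain; C1 epimers) | CC(C)OC(=O)C(=C)[C@@H]1[C@H](O)CC(=C)C2CCC(CO[Si](C)(C)C(C)(C)C)=C[C@@]12O | intermediate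
16 | 8-O-tert-butyldimethylsilyl ether of 15 | CC(C)OC(=O)C(=C)[C@@H]1[C@H](O[Si](C)(C)C(C)(C)C)CC(=C)C2CCC(CO[Si](C)(C)C(C)(C)C)=C[C@@]12O | intermediate
17 | {(1E,5E,8R,9R)-9-{[tert-butyl(dimethyl)silyl]oxy}-5-({[tert-butyl(dimethyl)silyl]oxy}methyl)-7-oxo-8-[3-oxo-3-(propan-2-yloxy)prop-1-en-2-yl]cyclodeca-1,5-dien-1-yl}methyl 2-methylprop-2-enoate (7R,8R; both ring alkenes ring-cis) | C=C(C)C(=O)OC/C1=C/CC/C(CO[Si](C)(C)C(C)(C)C)=C\C(=O)[C@H](C(=C)C(=O)OC(C)C)[C@H](O[Si](C)(C)C(C)(C)C)C1 | intermediate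
18 | {(1E,5E,8R,9R)-9-hydroxy-5-(hydroxymethyl)-7-oxo-8-[3-oxo-3-(propan-2-yloxy)prop-1-en-2-yl]cyclodeca-1,5-dien-1-yl}methyl 2-methylprop-2-enoate | C=C(C)C(=O)OC/C1=C/CC/C(CO)=C\C(=O)[C@H](C(=C)C(=O)OC(C)C)[C@H](O)C1 | intermediate
19 | {(1E,5E,8R,9R)-5-(acetoxymethyl)-9-hydroxy-7-oxo-8-[3-oxo-3-(propan-2-yloxy)prop-1-en-2-yl]cyclodeca-1,5-dien-1-yl}methyl 2-methylprop-2-enoate | C=C(C)C(=O)OC/C1=C/CC/C(COC(C)=O)=C\C(=O)[C@H](C(=C)C(=O)OC(C)C)[C@H](O)C1 | intermediate
20 | {(1E,5E,7R,8R,9R)-5-(acetoxymethyl)-7,9-dihydroxy-8-[3-oxo-3-(propan-2-yloxy)prop-1-en-2-yl]cyclodeca-1,5-dien-1-yl}methyl 2-methylprop-2-enoate (6R,7R,8R) | C=C(C)C(=O)OC/C1=C/CC/C(COC(C)=O)=C\[C@@H](O)[C@H](C(=C)C(=O)OC(C)C)[C@H](O)C1 | intermediate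
21 | [(3aR,4R,6E,10E,11aR)-10-(acetoxymethyl)-4-hydroxy-3-methylidene-2-oxo-2,3,3a,4,5,8,9,11a-octahydrocyclodeca[b]furan-6-yl]methyl 2-methylprop-2-enoate (6R,7R,8R) | C=C(C)C(=O)OC/C1=C/CC/C(COC(C)=O)=C\[C@H]2OC(=O)C(=C)[C@@H]2[C@H](O)C1 | target

## Step count and risk

Total steps: 12. Longest linear sequence: 10 (steps 1–4 and 7–12); steps 5–6 form the side branch.

**Step 10 (proposed new ring expansion).** The alkoxide could instead eliminate across the acrylate arm (reverse of step 8), palladium could oxidise allylic C–H bonds, or the allyl might not equilibrate to the ring-cis form. The fallback sets out from 16 (cis-fused C1 epimer, separated) and comes back at 17, using a stereospecific epoxy-alcohol Grob fragmentation. NBS in wet DME adds to the 1,1-disubstituted alkene to give the bromohydrin F6. K2CO3 closes it to the spiro-epoxide F7, with oxygen on the face anti to the original bromonium. Ti(OiPr)4 in CH2Cl2 at 40 °C then fragments the C1–C6 bond antiperiplanar to the epoxide C–O bond to give the hydroxymethyl dienone F8, and methacryloyl chloride with 2,6-lutidine acylates it to 17.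

**Step 8 (Barbier cyclisation).** The H7/H8 cis outcome relies on hydroxyl chelation overriding allylic strain, and the product can lactonise prematurely. The fallback sets out from 14 and comes back at 15, enforcing the relationship with a lactone tether. Bromide-mediated E/Z equilibration with acid lactonisation (LiBr, CSA, MeCN, 50 °C) converts 14 into the butenolide F3. Indium in THF/H2O then cyclises it to the cis-fused tricyclic lactone F4, where the tether allows C6 to reach C7 only from the C9 face. LiOH opens the lactone to the lithium carboxylate F5, which 2-iodopropane in DMF alkylates to 15.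

**Step 7 (asymmetric allylation).** Facial control on this unusual enal is unproven, and the allylsilane could add intramolecularly to the ring A enone. The fallback sets out from 7 and 12 and comes back at 14, moving stereocontrol to a reagent-controlled ketone reduction. BF3·OEt2 in CH2Cl2 at −78 °C gives the racemic alcohol F1. Dess–Martin periodinane oxidises it to the ketone F2. Corey–Bakshi–Shibata reduction ((S)-2-methyl-CBS-oxazaborolidine, catecholborane, toluene, −78 °C; alkenyl arm as the large group) returns (R)-alcohol 14.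

## Further compounds

F1 | step 7 | propan-2-yl (2Z)-2-(bromomethyl)-4-hydroxy-6-[4-({[tert-butyl(dimethyl)silyl]oxy}methyl)-2-oxocyclohex-3-en-1-yl]hepta-2,6-dienoate (racemic at C8) | O=C1C=C(CO[Si](C)(C)C(C)(C)C)CCC1C(=C)CC(O)/C=C(\CBr)C(=O)OC(C)C
F2 | step 7 | propan-2-yl (2Z)-2-(bromomethyl)-4-oxo-6-[4-({[tert-butyl(dimethyl)silyl]oxy}methyl)-2-oxocyclohex-3-en-1-yl]hepta-2,6-dienoate | O=C1C=C(CO[Si](C)(C)C(C)(C)C)CCC1C(=C)CC(=O)/C=C(\CBr)C(=O)OC(C)C
F3 | step 8 | (5R)-3-(bromomethyl)-5-{2-[4-({[tert-butyl(dimethyl)silyl]oxy}methyl)-2-oxocyclohex-3-en-1-yl]prop-2-en-1-yl}furan-2(5H)-one | O=C1O[C@H](CC(=C)C2CCC(CO[Si](C)(C)C(C)(C)C)=CC2=O)C=C1CBr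
F4 | step 8 | tricyclic cis-fused 8,12-lactone of the acid of 15 (7R,8R; tertiary C6 hydroxyl free; C1 epimers) | O=C1O[C@@H]2CC(=C)C3CCC(CO[Si](C)(C)C(C)(C)C)=C[C@@]3(O)[C@@H]2C1=C
F5 | step 8 | lithium carboxylate corresponding to 15 | [Li+].[O-]C(=O)C(=C)[C@@H]1[C@H](O)CC(=C)C2CCC(CO[Si](C)(C)C(C)(C)C)=C[C@@]12O
F6 | step 10 | bromohydrin of 16 (C10 hydroxyl, C14 bromide) | CC(C)OC(=O)C(=C)[C@@H]1[C@H](O[Si](C)(C)C(C)(C)C)CC(O)(CBr)C2CCC(CO[Si](C)(C)C(C)(C)C)=C[C@@]12O
F7 | step 10 | spiro-epoxide of 16 (C10–O–C14 oxirane) | CC(C)OC(=O)C(=C)[C@@H]1[C@H](O[Si](C)(C)C(C)(C)C)CC3(CO3)C2CCC(CO[Si](C)(C)C(C)(C)C)=C[C@@]12O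
F8 | step 10 | C14-hydroxy analogue of 17 (free allylic alcohol) | OC/C1=C/CC/C(CO[Si](C)(C)C(C)(C)C)=C\C(=O)[C@H](C(=C)C(=O)OC(C)C)[C@H](O[Si](C)(C)C(C)(C)C)C1
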